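(The data were generated by integration for an exercise; scatter was added.)

The maple run opened the meeting: target read 48 % at 3.00 h and 64 % at 40.0 h, a quick burst and then a crawl.

| setting | maple | oak | elm | violet | grey |
|---|---|---|---|---|---|
| substrate | 0.020 M | 0.010 M | 0.040 M | 0.020 M | 0.020 M |
| remark | run made earlier | run made earlier | run made earlier | everything together in a closed stirred flask, run for 40 h | a single well-mixed tank run continuously and read at steady state, 40 h in it on average |
| time |  |  |  | 40 h |  |

| run | time / h | target / % | substrate / % |
|---|---|---|---|
| maple | 3.00 | 48 | 11 |
| maple | 6.00 | 49 | 10 |
| maple | 12.0 | 53 | 10 |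
| maple | 20.0 | 57 | 6 |
| maple | 40.0 | 64 | 3 |
| oak | 4.00 | 36 | 15 |
| oak | 12.0 | 42 | 12 |
| oak | 20.0 | 46 | 11 |
| oak | 30.0 | 49 | 11 |
| oak | 50.0 | 58 | 5 |
| elm | 4.00 | 60 | 6 |
| elm | 12.0 | 62 | 7 |
| elm | 20.0 | 68 | 6 |
| elm | 30.0 | 69 | 4 |
| elm | 50.0 | 72 | 2 |

(scatter of a reading: 1.5 percentage points)

* the set-up with the highest amount of target at the outlet or at the end, in percent of the substrate put in ("none" if the first two lie within 2 percentage points) (violet / grey / none)
* amount of target at the outlet or at the end, in percent of the substrate put in, violet
* amount of target at the outlet or at the end, in percent of the substrate put in, grey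

- a species is counted by the substrate in it: one target counts as two
- the stated concentrations are those of everything mixed, before any reaction; amounts are the same in each set-up
- the analysis behind the earlier runs scatters by 1.5 percentage points, standard deviation
- the earlier runs were made in a closed, stirred flask

I proposed 69.7 h, read from those two maple readings, as the tail half-life, the time, reckoned as first-order between them, in which the part of the charge not yet target halves after the burst. I argued that violet repeats the maple recipe, so it should stand at the maple reading of 64 %, give or take 1.5 percentage points.

For grey, I treated the tail as first-order. On that reckoning, a well-mixed tank with a mean stay of 40 h converts 28.4 % of that remainder. The early readings climb with charge, 36 % in oak, 48 % in maple and 60 % in elm, and I assumed low c(substrate) in the tank, so I took oak's reading as grey's burst. That gave 54.2 %.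

The forecast was then entered: violet best, 63 % for violet and 50 % for grey, since the tank “holds substrate low, which starves the second-order route”. My grey stood higher than the forecast's, but both put violet first.

The flasks gave 64.2 % in violet and 51.2 % in grey, so violet leads by 13 points, against a margin of 2 points.

    2 substrate → target (k = 40.1 M⁻¹ h⁻¹)
    substrate ⇌ dormant form (K = 2.90, k = 0.740 h⁻¹)
    target ⇌ isomer of the product (K = 0.277, k = 0.0529 h⁻¹)

The neighbour flask is violet read at 10 h, which lies 0.100 tail half-lives past maple's first reading, so the same reckoning puts its target at 51.5 %. The same reckoning puts violet at 56.1 % at 20.0 h, where it stood at 57.3 %. The neighbour holds more dormant form, the substrate's resting state, at 28.5 % than substrate at 8.58 %, and its target came to 51.4 %.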